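The oxolane ring (O1, C2 with the side chain, C3, C4–OH, C5 with pentyl) is cut at C3–C4 and O1–C5. The key step exploits the syn-1,3 pair C2–O1/C4–OH and the vicinal pair C4–OH/C5–O1, which together are the reduced aldol of a methyl ketone and an α-chloro aldehyde. In one flask the boron enolate of (R)-2-oxododec-11-en-3-yl dodecanoate adds to (R)-2-chloroheptanal, the boron aldolate is reduced to the syn-diol, and the new C2 hydroxyl displaces chloride with inversion. Both precursors are acyclic, the laurate is already in place, and the step delivers the target without protecting groups.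

Key step: step 6

Remark: the (5R)-imidazolidinone is assumed to deliver the (R)-chloride, the mirror image of the established (5S)-to-(S) sense; both catalyst enantiomers are commercial.

Step 1
Reactants: 1 8-bromooct-1-ene; 2 methyl (R)-oxirane-2-carboxylate
Product: 4 methyl (R)-2-hydroxyundec-10-enoate, via oct-7-enylmagnesium bromide 3 (not isolated)
Conditions: Mg, THF, rt; CuI (10 mol %), 2, THF, −40 °C; aq NH4Cl
Reagents that add atoms: none
Why: Copper-catalysed Grignard opening of the glycidic ester (SN2 at the unsubstituted epoxide carbon) should outrun addition to the ester at low temperature, and because the C–O bond at the stereocentre is untouched, the (R) configuration of 2 becomes that of the future lauroyloxy carbon.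

Step 2
Reactants: 4 methyl (R)-2-hydroxyundec-10-enoate
Product: 5 (R)-2-hydroxy-N-methoxy-N-methylundec-10-enamide
Conditions: MeNH(OMe)·HCl, i-PrMgCl, THF, −20 to 0 °C; aq NH4Cl
Reagents that add atoms: N,O-dimethylhydroxylamine hydrochloride, CNOC.Cl
Why: Weinreb amide formation by aminolysis of the ester with the chloromagnesium amide made in the flask occurs only at the acyl carbon, with the free hydroxyl present as an inert magnesium alkoxide, so the stereocentre is retained.

Step 3
Reactants: 5 (R)-2-hydroxy-N-methoxy-N-methylundec-10-enamide
Product: 6 (R)-3-hydroxydodec-11-en-2-one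
Conditions: MeMgBr (excess), THF, 0 °C; aq NH4Cl
Reagents that add atoms: methylmagnesium bromide, C[Mg]Br
Why: Weinreb ketone synthesis, in which the chelated tetrahedral magnesium adduct survives until the quench, so a second addition is prevented and the methyl ketone forms without loss of the adjacent stereocentre.

Step 4
Reactants: 6 (R)-3-hydroxydodec-11-en-2-one; 7 dodecanoyl chloride
Product: 8 (R)-2-oxododec-11-en-3-yl dodecanoate
Conditions: pyridine, CH2Cl2, 0 °C to rt
Reagents that add atoms: none
Why: O-acylation of a secondary alcohol with an acid chloride, where pyridine is too weak a base to enolise the α-acyloxy ketone, so the stereocentre should stay intact and the ester of the target is in place before the ring is made.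

Step 5
Reactants: 9 heptanal
Product: 10 (R)-2-chloroheptanal
Conditions: (5R)-5-benzyl-2,2,3-trimethylimidazolidin-4-one·TFA (5 mol %), 2,3,4,5,6,6-hexachlorocyclohexa-2,4-dien-1-one, acetone, −30 °C; cold pentane filtration, used at once
Reagents that add atoms: 2,3,4,5,6,6-hexachlorocyclohexa-2,4-dien-1-one, O=C1C(Cl)=C(Cl)C(Cl)=C(Cl)C1(Cl)Cl
Why: Enamine-catalysed α-chlorination of an aldehyde, in which the (E)-enamine turns away from the gem-dimethyl group, the benzyl group covers one face and chlorine is delivered to the other, setting the (R)-C–Cl centre that later becomes C5 of the ring by inversion.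

Step 6
Reactants: 8 (R)-2-oxododec-11-en-3-yl dodecanoate; 10 (R)-2-chloroheptanal
Product: 14 (1R)-1-[(2R,4S,5S)-4-hydroxy-5-pentyloxolan-2-yl]dec-9-en-1-yl dodecanoate, via enol dicyclohexylborinate 11 (not isolated), via boron aldolate 12 (not isolated), via syn-chlorodiol 13 (not isolated)
Conditions: c-Hex2BCl, Et3N, Et2O, 0 °C; 10, −78 to −20 °C; LiBH4, THF, −78 °C; MeOH then pH 7 phosphate buffer (Na2HPO4/NaH2PO4), −78 °C to rt; Et2O distilled off, sealed vessel, 100 °C
Reagents that add atoms: none
Why: c-Hex2BCl/Et3N enolises 8 on its methyl side to 11, whose boron aldol addition to 10 makes the C3–C4 bond; LiBH4 then reduces the six-membered boron chelate 12, and in the buffered hot aqueous methanol the new C2 hydroxyl of 13 displaces the secondary chloride and makes the O1–C5 bond. The closest known reaction types are the boron aldol/in situ borohydride sequence to syn-1,3-diols (Narasaka–Prasad-type chelate reduction) and the neutral thermal cyclisation of 4-chloro-1,3-diols to 3-hydroxytetrahydrofurans (intramolecular Williamson-type SN2). The only ring closes in the 5-exo-tet mode with inversion, so the (R)-C–Cl centre becomes (S)-C5 and the pentyl group ends cis to the C4 hydroxyl. C4 is controlled by the α-chloro stereocentre of 10 (Cornforth-type transition state, 1,2-anti chlorohydrin), and C2 by external hydride attack on the chelate (1,3-syn to C4), a sense that polar Felkin–Anh control from the lauroyloxy carbon C1' (threo) reinforces. The step needs regioselective enolisation, secured by the bulky boron chloride and the branched acyloxy-bearing α'-carbon; survival of ester and alkene, secured by hydride at −78 °C with a cold methanol quench and by pH 7; and oxygen selectivity in the closure, secured by the absence of base (no alkoxide, hence no epoxide from the C4 hydroxyl) and by the kinetic advantage of the five-membered over any six-membered closure.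

Compound list
1 | 8-bromooct-1-ene | C=CCCCCCCBr | starting material
2 | methyl (R)-oxirane-2-carboxylate | COC(=O)[C@H]1CO1 | starting material
3 | oct-7-enylmagnesium bromide | C=CCCCCCC[Mg]Br | intermediate
4 | methyl (R)-2-hydroxyundec-10-enoate | C=CCCCCCCC[C@@H](O)C(=O)OC | intermediate
5 | (R)-2-hydroxy-N-methoxy-N-methylundec-10-enamide | C=CCCCCCCC[C@@H](O)C(=O)N(C)OC | intermediate
6 | (R)-3-hydroxydodec-11-en-2-one | C=CCCCCCCC[C@@H](O)C(C)=O | intermediate
7 | dodecanoyl chloride | CCCCCCCCCCCC(=O)Cl | starting material
8 | (R)-2-oxododec-11-en-3-yl dodecanoate | C=CCCCCCCC[C@@H](OC(=O)CCCCCCCCCCC)C(C)=O | intermediate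
9 | heptanal | CCCCCCC=O | starting material
10 | (R)-2-chloroheptanal | CCCCC[C@@H](Cl)C=O | intermediate
11 | (R)-2-(dicyclohexylboryloxy)dodeca-1,11-dien-3-yl dodecanoate | C=CCCCCCCC[C@@H](OC(=O)CCCCCCCCCCC)C(=C)OB(C1CCCCC1)C1CCCCC1 | intermediate
12 | (6R,7S,10R)-6-chloro-7-(dicyclohexylboryloxy)-9-oxononadec-18-en-10-yl dodecanoate | C=CCCCCCCC[C@@H](OC(=O)CCCCCCCCCCC)C(=O)C[C@H](OB(C1CCCCC1)C1CCCCC1)[C@H](Cl)CCCCC | intermediate
13 | (6R,7S,9R,10R)-6-chloro-7,9-dihydroxynonadec-18-en-10-yl dodecanoate | C=CCCCCCCC[C@@H](OC(=O)CCCCCCCCCCC)[C@H](O)C[C@H](O)[C@H](Cl)CCCCC | intermediate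
14 | (1R)-1-[(2R,4S,5S)-4-hydroxy-5-pentyloxolan-2-yl]dec-9-en-1-yl dodecanoate | C=CCCCCCCC[C@@H](OC(=O)CCCCCCCCCCC)[C@H]1C[C@H](O)[C@H](CCCCC)O1 | target

Total step count: 6
Longest linear sequence: 5 (steps 1, 2, 3, 4, 6)

Steps most likely to fail

Step 6. Several processes could go wrong:
- The facial bias of the chiral enolate may oppose the Cornforth preference of the aldehyde and lower the facial selectivity.
- Free amine may erode the configuration of the chloro aldehyde.
- Borane left after hydride transfer may hydroborate the terminal alkene.
- The hot neutral closure may be accompanied by acyl migration or ester solvolysis.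

The fallback separates the events and uses an open, amine-free transition state. It sets out from 8. Kinetic silylation (LiHMDS with TMSCl present, THF, −78 °C) gives (R)-2-(trimethylsilyloxy)dodeca-1,11-dien-3-yl dodecanoate F1. A BF3·OEt2-mediated Mukaiyama aldol addition of F1 to 10 at −78 °C gives the isolable (6R,7S,10R)-6-chloro-7-hydroxy-9-oxononadec-18-en-10-yl dodecanoate F2, whose diastereomers can be separated. Et2BOMe/NaBH4 in THF–MeOH at −78 °C then returns to the route at 13. This is closed at room temperature with AgOTf/Ag2O in THF to give 14.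

Step 1. The Grignard reagent may add to the ester faster than the copper-mediated epoxide opening proceeds, and the product alkoxide may trigger transesterification or oligomerisation. The fallback masks the acyl group as a carboxylate. It sets out from 2. KOH in EtOH at 0 °C gives potassium (R)-oxirane-2-carboxylate F3. This is opened with 3 and CuI in THF to give, after acidification, (R)-2-hydroxyundec-10-enoic acid F4. Carbodiimide coupling (EDC·HCl, N-methylmorpholine, MeNH(OMe)·HCl, CH2Cl2) comes back to the route at 5.

Step 5. Face selection in the enamine chlorination may be incomplete, and the configuration of the labile α-chloro aldehyde may be lost on handling. The fallback uses an auxiliary and a configurationally stable storage form, and it sets out from 9.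
- Pinnick oxidation (NaClO2, NaH2PO4, 2-methylbut-2-ene) gives heptanoic acid F5.
- Mixed-anhydride acylation (PivCl, Et3N, LiCl) of (R)-4-benzyloxazolidin-2-one gives (R)-4-benzyl-3-heptanoyloxazolidin-2-one F6.
- Bu2BOTf/i-Pr2NEt enolisation and NCS give (R)-4-benzyl-3-[(R)-2-chloroheptanoyl]oxazolidin-2-one F7, which can be freed of its diastereomer by chromatography.
- LiBH4 in wet Et2O gives (R)-2-chloroheptan-1-ol F8.
- Dess–Martin oxidation directly before use comes back to the route at 10.

Further compounds
F1 | step 6 | (R)-2-(trimethylsilyloxy)dodeca-1,11-dien-3-yl dodecanoate | C=CCCCCCCC[C@@H](OC(=O)CCCCCCCCCCC)C(=C)O[Si](C)(C)C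
F2 | step 6 | (6R,7S,10R)-6-chloro-7-hydroxy-9-oxononadec-18-en-10-yl dodecanoate | C=CCCCCCCC[C@@H](OC(=O)CCCCCCCCCCC)C(=O)C[C@H](O)[C@H](Cl)CCCCC
F3 | step 1 | potassium (R)-oxirane-2-carboxylate | [K+].[O-]C(=O)[C@H]1CO1
F4 | step 1 | (R)-2-hydroxyundec-10-enoic acid | C=CCCCCCCC[C@@H](O)C(=O)O
F5 | step 5 | heptanoic acid | CCCCCCC(=O)O
F6 | step 5 | (R)-4-benzyl-3-heptanoyloxazolidin-2-one | CCCCCCC(=O)N1[C@H](Cc2ccccc2)COC1=O
F7 | step 5 | (R)-4-benzyl-3-[(R)-2-chloroheptanoyl]oxazolidin-2-one | CCCCC[C@@H](Cl)C(=O)N1[C@H](Cc2ccccc2)COC1=O
F8 | step 5 | (R)-2-chloroheptan-1-ol | CCCCC[C@@H](Cl)CO
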